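**Retrosynthetic overview**

1. Arteminorin C comes from hydrogenolysis of its 7,7'-dibenzyl ether, which comes from thermal isomerization of a 4-(benzyloxy)furan-2-yl (Z)-2-(coumarin-3-yl)pent-2-en-4-ynoate.
2. Structural feature: with unit A the 7-hydroxy-6,8-dimethoxycoumarin (O1 to C8a) and unit B the 6,7-dihydroxycoumarin (primed atoms), C8a', C8', C7' and C6' of ring B are C2, C3, C4 and C5 of a 2,4-dioxygenated furan whose ring oxygen becomes the 6'-OH. C4a' and C5' are a terminal alkyne, and O1'-C2'-C3'=C4' is the ester tether.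
3. The furyl ester comes from O-acylation of the benzyl tetronate dienolate with the (Z)-enynoic acid. The Z alkene is set by chelation-controlled enol tosylation of the formylated coumarin-3-acetate and Sonogashira coupling, because a direct condensation with a propynal would be expected to favour the E isomer.
4. The coumarin-3-acetic acid comes from a Perkin-type condensation of succinic anhydride with the salicylaldehyde made from syringaldehyde (benzylation, bromination, borylation/oxidation).
5. Ring order: the benzene ring of unit A is bought, the pyranone of unit A closes in step 4, and the pyranone and benzene rings of unit B close together in step 12.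

Key step: step 12

Assumption: the alpha-formyl ester is written as its hydrogen-bonded enol, the lithium ester enolate with an arbitrary geometry, and the oxa-bridged cycloadduct as one enantiomer of a racemate; none of these choices is carried into a later compound.

**Route**

Step 1
Reactants: 1 syringaldehyde
Product: 2 4-(benzyloxy)-3,5-dimethoxybenzaldehyde
Conditions: BnBr, K2CO3, DMF, 60 °C
Reagents that add atoms: benzyl bromide, BrCc1ccccc1
Why: Williamson ether synthesis on the acidic phenol para to the aldehyde should be clean and installs the benzyl group that is kept until the last step.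

Step 2
Reactants: 2 4-(benzyloxy)-3,5-dimethoxybenzaldehyde
Product: 3 4-(benzyloxy)-2-bromo-3,5-dimethoxybenzaldehyde
Conditions: NBS, MeCN, rt, dark
Reagents that add atoms: N-bromosuccinimide, O=C1CCC(=O)N1Br
Why: electrophilic aromatic bromination can only occur at the two equivalent free positions, each activated by an ortho and a para alkoxy group, as is usual for 3,4,5-trialkoxybenzaldehydes.

Step 3
Reactants: 3 4-(benzyloxy)-2-bromo-3,5-dimethoxybenzaldehyde
Product: 5 4-(benzyloxy)-2-hydroxy-3,5-dimethoxybenzaldehyde, via aryl pinacolboronate 4 (not isolated)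
Conditions: B2pin2, PdCl2(dppf), KOAc, dioxane, 90 °C; then NaBO3·4H2O, THF/H2O, rt
Reagents that add atoms: sodium perborate, [Na+].[Na+].O[B-]1(O)OO[B-](O)(O)OO1 (phenol oxygen of 5); bis(pinacolato)diboron, CC1(C)OB(OC1(C)C)B1OC(C)(C)C(C)(C)O1 (boryl group of 4 only)
Why: Miyaura borylation tolerates the aldehyde and is followed in the same flask by perborate oxidation of the C-B bond, an oxidant mild enough that the new salicylaldehyde should not suffer Dakin oxidation.

Step 4
Reactants: 5 4-(benzyloxy)-2-hydroxy-3,5-dimethoxybenzaldehyde; 6 succinic anhydride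
Product: 7 2-[7-(benzyloxy)-6,8-dimethoxy-2-oxo-2H-chromen-3-yl]acetic acid
Conditions: succinic anhydride (4 equiv), Et3N, 140 °C; then aq. HCl
Reagents that add atoms: none
Why: in this Perkin-type condensation the phenol is O-succinylated, the methylene alpha to the new aryl ester attacks the aldehyde intramolecularly and dehydration closes the six-membered pyranone of unit A with the CH2CO2H arm at C3, the excess anhydride holding back a second condensation at that arm.

Step 5
Reactants: 7 2-[7-(benzyloxy)-6,8-dimethoxy-2-oxo-2H-chromen-3-yl]acetic acid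
Product: 8 2-(trimethylsilyl)ethyl 2-[7-(benzyloxy)-6,8-dimethoxy-2-oxo-2H-chromen-3-yl]acetate
Conditions: Me3SiCH2CH2OH, EDC·HCl, DMAP (cat.), CH2Cl2, rt
Reagents that add atoms: 2-(trimethylsilyl)ethanol, OCC[Si](C)(C)C
Why: Steglich esterification gives an ester that fluoride can later cleave without hydroxide, which would open the lactone.

Step 6
Reactants: 8 2-(trimethylsilyl)ethyl 2-[7-(benzyloxy)-6,8-dimethoxy-2-oxo-2H-chromen-3-yl]acetate
Product: 10 2-(trimethylsilyl)ethyl (Z)-2-[7-(benzyloxy)-6,8-dimethoxy-2-oxo-2H-chromen-3-yl]-3-hydroxyprop-2-enoate, via lithium ester enolate 9 (not isolated)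
Conditions: LiN(SiMe3)2 (2.2 equiv), THF, -78 °C; HCO2CH2CF3, -78 to 0 °C; then 1 M HCl
Reagents that add atoms: 2,2,2-trifluoroethyl formate, O=COCC(F)(F)F (formyl carbon and oxygen); LiN(SiMe3)2, [Li+].C[Si](C)(C)[N-][Si](C)(C)C (lithium of 9 only)
Why: crossed Claisen formylation of the ester enolate uses a very reactive formate whose trifluoroethoxide leaving group is too weak a nucleophile to open the lactone or exchange the ester, and the second equivalent of base takes up the acidic product.

Step 7
Reactants: 10 2-(trimethylsilyl)ethyl (Z)-2-[7-(benzyloxy)-6,8-dimethoxy-2-oxo-2H-chromen-3-yl]-3-hydroxyprop-2-enoate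
Product: 11 2-(trimethylsilyl)ethyl (Z)-2-[7-(benzyloxy)-6,8-dimethoxy-2-oxo-2H-chromen-3-yl]-3-(tosyloxy)prop-2-enoate
Conditions: TsCl, TMEDA, LiCl, MeCN, 0 °C
Reagents that add atoms: p-toluenesulfonyl chloride, Cc1ccc(cc1)S(Cl)(=O)=O
Why: O-sulfonylation of the lithium-chelated enolate, in which the enolate oxygen is held cis to the ester carbonyl in a six-membered chelate, is the established way to (Z)-enol tosylates of alpha-formyl and beta-keto esters and sets the alkene geometry that the key step needs.

Step 8
Reactants: 11 2-(trimethylsilyl)ethyl (Z)-2-[7-(benzyloxy)-6,8-dimethoxy-2-oxo-2H-chromen-3-yl]-3-(tosyloxy)prop-2-enoate; 12 trimethylsilylacetylene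
Product: 13 2-(trimethylsilyl)ethyl (Z)-2-[7-(benzyloxy)-6,8-dimethoxy-2-oxo-2H-chromen-3-yl]-5-(trimethylsilyl)pent-2-en-4-ynoate
Conditions: PdCl2(PPh3)2, CuI, iPr2NEt, MeCN, 50 °C
Reagents that add atoms: none
Why: Sonogashira coupling of the activated beta-tosyloxy acrylate proceeds with retention of alkene geometry, so the alkynyl group should arrive cis to the ester.

Step 9
Reactants: 13 2-(trimethylsilyl)ethyl (Z)-2-[7-(benzyloxy)-6,8-dimethoxy-2-oxo-2H-chromen-3-yl]-5-(trimethylsilyl)pent-2-en-4-ynoate
Product: 14 (Z)-2-[7-(benzyloxy)-6,8-dimethoxy-2-oxo-2H-chromen-3-yl]pent-2-en-4-ynoic acid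
Conditions: Bu4NF (3 equiv), THF, 0 °C to rt; then 0.5 M HCl
Reagents that add atoms: none
Why: fluoride-induced fragmentation of the 2-(trimethylsilyl)ethyl ester with loss of ethylene and protodesilylation of the alkyne should occur in one operation and leave the lactone, the benzyl ether and the Z alkene untouched, provided that copper and palladium residues of step 8 have been removed.

Step 10
Reactants: 15 tetronic acid
Product: 16 4-(benzyloxy)furan-2(5H)-one
Conditions: BnOH, PPh3, DIAD, THF, 0 °C to rt
Reagents that add atoms: benzyl alcohol, OCc1ccccc1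
Why: Mitsunobu alkylation of the acidic vinylogous acid takes place on oxygen and gives the 4-alkoxybutenolide.

Step 11
Reactants: 14 (Z)-2-[7-(benzyloxy)-6,8-dimethoxy-2-oxo-2H-chromen-3-yl]pent-2-en-4-ynoic acid; 16 4-(benzyloxy)furan-2(5H)-one
Product: 19 4-(benzyloxy)furan-2-yl (Z)-2-[7-(benzyloxy)-6,8-dimethoxy-2-oxo-2H-chromen-3-yl]pent-2-en-4-ynoate, via potassium furanolate 17 (not isolated), via acid chloride 18 (not isolated)
Conditions: 14, Me2C=C(Cl)NMe2, CH2Cl2, 0 °C; 16, KN(SiMe3)2, THF, -78 °C; combine at -78 °C; pH 7 buffer, neutral alumina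
Reagents that add atoms: 1-chloro-N,N,2-trimethylprop-1-en-1-amine, CC(C)=C(Cl)N(C)C (chlorine of 18 only); KN(SiMe3)2, [K+].C[Si](C)(C)[N-][Si](C)(C)C (potassium of 17 only)
Why: in this O-acylation of a butenolide dienolate the hard acid chloride, made under neutral conditions, should be attacked at oxygen by the potassium 2-furanolate as in the preparation of 2-silyloxy- and 2-acyloxyfurans from butenolides, and no nucleophilic amine catalyst is present that could move the acyl group to carbon.

Step 12
Reactants: 19 4-(benzyloxy)furan-2-yl (Z)-2-[7-(benzyloxy)-6,8-dimethoxy-2-oxo-2H-chromen-3-yl]pent-2-en-4-ynoate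
Product: 21 7,7'-di-O-benzyl arteminorin C, via oxanorbornadiene adduct 20 (not isolated)
Conditions: BHT (cat.), degassed o-C6H4Cl2 (0.01 M), 150 °C, sealed tube
Reagents that add atoms: none
Why: Proposed new method: the furan of 19, raised in energy by its 4-benzyloxy and 2-acyloxy donors, should add as the diene across the terminal alkyne, which is lowered in energy by conjugation with the acrylate, in an intramolecular [4+2] that forms C4a'-C8a' and C5'-C6' and gives adduct 20; the closest known reaction type is the intramolecular Diels-Alder reaction of 2-amino- and 2-alkoxy-substituted furans with tethered alkenes or alkynes, which ends in ring opening and aromatization. The pyranone of unit B closes as the six-membered ring defined by the four-atom tether O1'-C2'-C3'=C4' between furan C2 and the inner alkyne carbon, and the benzene ring closes as the six-membered ring of the cycloaddition. Ionization of the C8a'-O bridge bond gives a cation stabilized by O1' and, through C8'=C7', by the benzyloxy group, and loss of the C6' proton gives the 6'-phenol, so the step is an isomerization driven by aromatization of both new rings. The two bridgehead centres of 20 are tied to each other by the bridge and vanish on aromatization, so no stereocentre has to be controlled. Regiochemistry is needed and is secured by the tether, which can only bring the inner alkyne carbon to the acyloxy-bearing furan carbon, and by the fact that only the C8a'-O bond can open productively because C6' alone carries a hydrogen; the Z alkene from steps 7 and 8 holds the alkyne on the ester side, and the three-atom path to C3=C4 of ring A would need a strained five-membered closure with no aromatic outlet. High dilution and an acid-free, catalyst-free medium are meant to hold back intermolecular cycloaddition and O-to-C acyl migration while the ester reaches its less favoured rotamer.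

Step 13
Reactants: 21 7,7'-di-O-benzyl arteminorin C
Product: 22 arteminorin C
Conditions: H2 (1 atm), 10% Pd/C, EtOAc/MeOH, rt
Reagents that add atoms: none
Why: hydrogenolysis of the two aryl benzyl ethers is much faster than reduction of the hindered, aryl-substituted C3=C4 bonds of the two coumarins, so the reaction should stop at the target if hydrogen uptake is followed.

**Compound list**

1 | syringaldehyde | COc1cc(C=O)cc(OC)c1O | starting material
2 | 4-(benzyloxy)-3,5-dimethoxybenzaldehyde | COc1cc(C=O)cc(OC)c1OCc1ccccc1 | intermediate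
3 | 4-(benzyloxy)-2-bromo-3,5-dimethoxybenzaldehyde | COc1cc(C=O)c(Br)c(OC)c1OCc1ccccc1 | intermediate
4 | 4-(benzyloxy)-3,5-dimethoxy-2-(4,4,5,5-tetramethyl-1,3,2-dioxaborolan-2-yl)benzaldehyde (not isolated) | COc1cc(C=O)c(B2OC(C)(C)C(C)(C)O2)c(OC)c1OCc1ccccc1 | intermediate
5 | 4-(benzyloxy)-2-hydroxy-3,5-dimethoxybenzaldehyde | COc1cc(C=O)c(O)c(OC)c1OCc1ccccc1 | intermediate
6 | succinic anhydride | O=C1CCC(=O)O1 | starting material
7 | 2-[7-(benzyloxy)-6,8-dimethoxy-2-oxo-2H-chromen-3-yl]acetic acid | COc1cc2cc(CC(=O)O)c(=O)oc2c(OC)c1OCc1ccccc1 | intermediate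
8 | 2-(trimethylsilyl)ethyl 2-[7-(benzyloxy)-6,8-dimethoxy-2-oxo-2H-chromen-3-yl]acetate | COc1cc2cc(CC(=O)OCC[Si](C)(C)C)c(=O)oc2c(OC)c1OCc1ccccc1 | intermediate
9 | lithium enolate of 8 (not isolated; OLi drawn cis to the coumarinyl group) | [Li+].[O-]/C(OCC[Si](C)(C)C)=C\c1cc2cc(OC)c(OCc3ccccc3)c(OC)c2oc1=O | intermediate
10 | 2-(trimethylsilyl)ethyl (Z)-2-[7-(benzyloxy)-6,8-dimethoxy-2-oxo-2H-chromen-3-yl]-3-hydroxyprop-2-enoate (enol form of the alpha-formyl ester) | O/C=C(\C(=O)OCC[Si](C)(C)C)c1cc2cc(OC)c(OCc3ccccc3)c(OC)c2oc1=O | intermediate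
11 | 2-(trimethylsilyl)ethyl (Z)-2-[7-(benzyloxy)-6,8-dimethoxy-2-oxo-2H-chromen-3-yl]-3-(tosyloxy)prop-2-enoate | Cc1ccc(cc1)S(=O)(=O)O/C=C(\C(=O)OCC[Si](C)(C)C)c1cc2cc(OC)c(OCc3ccccc3)c(OC)c2oc1=O | intermediate
12 | trimethylsilylacetylene | C#C[Si](C)(C)C | starting material
13 | 2-(trimethylsilyl)ethyl (Z)-2-[7-(benzyloxy)-6,8-dimethoxy-2-oxo-2H-chromen-3-yl]-5-(trimethylsilyl)pent-2-en-4-ynoate | C[Si](C)(C)C#C/C=C(\C(=O)OCC[Si](C)(C)C)c1cc2cc(OC)c(OCc3ccccc3)c(OC)c2oc1=O | intermediate
14 | (Z)-2-[7-(benzyloxy)-6,8-dimethoxy-2-oxo-2H-chromen-3-yl]pent-2-en-4-ynoic acid | C#C/C=C(\C(=O)O)c1cc2cc(OC)c(OCc3ccccc3)c(OC)c2oc1=O | intermediate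
15 | tetronic acid | O=C1CC(=O)CO1 | starting material
16 | 4-(benzyloxy)furan-2(5H)-one | O=C1C=C(OCc2ccccc2)CO1 | intermediate
17 | potassium 4-(benzyloxy)furan-2-olate (not isolated) | [K+].[O-]c1cc(OCc2ccccc2)co1 | intermediate
18 | (Z)-2-[7-(benzyloxy)-6,8-dimethoxy-2-oxo-2H-chromen-3-yl]pent-2-en-4-ynoyl chloride (not isolated) | C#C/C=C(\C(Cl)=O)c1cc2cc(OC)c(OCc3ccccc3)c(OC)c2oc1=O | intermediate
19 | 4-(benzyloxy)furan-2-yl (Z)-2-[7-(benzyloxy)-6,8-dimethoxy-2-oxo-2H-chromen-3-yl]pent-2-en-4-ynoate | C#C/C=C(\C(=O)Oc1cc(OCc2ccccc2)co1)c1cc2cc(OC)c(OCc3ccccc3)c(OC)c2oc1=O | intermediate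
20 | 7-(benzyloxy)-3-[7-(benzyloxy)-6,8-dimethoxy-2-oxo-2H-chromen-3-yl]-6,8a-epoxy-6,8a-dihydro-2H-chromen-2-one (oxanorbornadiene adduct, racemic, one enantiomer drawn, not isolated) | O=C1O[C@]23C=C(OCc4ccccc4)[C@H](O2)C=C3C=C1c1cc2cc(OC)c(OCc3ccccc3)c(OC)c2oc1=O | intermediate
21 | 7,7'-di-O-benzyl arteminorin C | COc1cc2cc(-c3cc4cc(O)c(OCc5ccccc5)cc4oc3=O)c(=O)oc2c(OC)c1OCc1ccccc1 | intermediate
22 | arteminorin C | COc1cc2cc(-c3cc4cc(O)c(O)cc4oc3=O)c(=O)oc2c(OC)c1O | target

**Step count and risks**

Total: 13 steps. Longest linear sequence: 12 steps (steps 1 to 9 and 11 to 13 from syringaldehyde); step 10 is a one-step branch.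

Step 12. The ester may not reach its reactive rotamer before the substrate is consumed by O-to-C acyl migration, intermolecular cycloaddition, cleavage of the furyl ester or cycloaddition across C3=C4 of ring A. The fallback uses known chemistry, sets out from acid 7 and comes back at target 22. Acid 7 and purchased 2,4,5-trihydroxybenzaldehyde F1 are heated with Ac2O and Et3N at 120 °C in a Perkin-Oglialoro condensation, the standard route to 3-arylcoumarins, which should build unit B directly and give 6',7'-di-O-acetyl-7-O-benzyl arteminorin C F2. Acidic methanolysis (HCl, MeOH, rt) should remove the two acetates to give 7-O-benzyl arteminorin C F3, and hydrogenolysis under the conditions of step 13 leads to 22.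

Step 11. The ambident furanolate may be acylated on carbon (C3 or C5) in place of oxygen, and the enol ester may be hydrolysed during isolation. The fallback avoids a metal enolate, sets out from butenolide 16 and acid 14 and comes back at ester 19. Soft enolization and silylation of 16 (tBuMe2SiOTf, Et3N, CH2Cl2, 0 °C) should give 4-(benzyloxy)-2-[(tert-butyldimethylsilyl)oxy]furan F4. Acid 14 is converted with cyanuric fluoride and pyridine into (Z)-2-[7-(benzyloxy)-6,8-dimethoxy-2-oxo-2H-chromen-3-yl]pent-2-en-4-ynoyl fluoride F5. Fluoride-catalysed acyl transfer between F4 and F5 (Bu4N[Ph3SiF2] cat., THF, 0 °C), the known O-acylation of silyl enol ethers by acyl fluorides driven by Si-F bond formation, gives 19.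

Step 7. Loss of chelation control, for example by competition of the lactone carbonyl for lithium, would erode the Z selectivity of the enol tosylation, and the stereoretentive coupling of step 8 would pass the wrong geometry on to the key step. The fallback sets the alkene by olefination in place of cross-coupling, sets out from ester 8 and comes back at enynoate 13. Bromination of the ester enolate (LiN(SiMe3)2, THF, -78 °C; NBS) should give 2-(trimethylsilyl)ethyl 2-bromo-2-[7-(benzyloxy)-6,8-dimethoxy-2-oxo-2H-chromen-3-yl]acetate F6 (racemic). Michaelis-Becker substitution with diphenyl phosphite and Et3N gives 2-(trimethylsilyl)ethyl 2-[7-(benzyloxy)-6,8-dimethoxy-2-oxo-2H-chromen-3-yl]-2-(diphenoxyphosphoryl)acetate F7 (racemic). Z-selective Horner-Wadsworth-Emmons olefination of F7 with purchased 3-(trimethylsilyl)propynal F8 (NaH, THF, -78 °C), in which the diaryl phosphonate places the aldehyde substituent cis to the ester, gives 13.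

**Further compounds**

F1 | step 12 | 2,4,5-trihydroxybenzaldehyde (purchased) | O=Cc1cc(O)c(O)cc1O
F2 | step 12 | 6',7'-di-O-acetyl-7-O-benzyl arteminorin C | COc1cc2cc(-c3cc4cc(OC(C)=O)c(OC(C)=O)cc4oc3=O)c(=O)oc2c(OC)c1OCc1ccccc1
F3 | step 12 | 7-O-benzyl arteminorin C | COc1cc2cc(-c3cc4cc(O)c(O)cc4oc3=O)c(=O)oc2c(OC)c1OCc1ccccc1
F4 | step 11 | 4-(benzyloxy)-2-[(tert-butyldimethylsilyl)oxy]furan | CC(C)(C)[Si](C)(C)Oc1cc(OCc2ccccc2)co1
F5 | step 11 | (Z)-2-[7-(benzyloxy)-6,8-dimethoxy-2-oxo-2H-chromen-3-yl]pent-2-en-4-ynoyl fluoride | C#C/C=C(\C(F)=O)c1cc2cc(OC)c(OCc3ccccc3)c(OC)c2oc1=O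
F6 | step 7 | 2-(trimethylsilyl)ethyl 2-bromo-2-[7-(benzyloxy)-6,8-dimethoxy-2-oxo-2H-chromen-3-yl]acetate (racemic) | COc1cc2cc(C(Br)C(=O)OCC[Si](C)(C)C)c(=O)oc2c(OC)c1OCc1ccccc1
F7 | step 7 | 2-(trimethylsilyl)ethyl 2-[7-(benzyloxy)-6,8-dimethoxy-2-oxo-2H-chromen-3-yl]-2-(diphenoxyphosphoryl)acetate (racemic) | COc1cc2cc(C(C(=O)OCC[Si](C)(C)C)P(=O)(Oc3ccccc3)Oc3ccccc3)c(=O)oc2c(OC)c1OCc1ccccc1
F8 | step 7 | 3-(trimethylsilyl)propynal (purchased) | C[Si](C)(C)C#CC=O
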